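**Assumption:** (4R,6R)-actinol (1), the industrial zeaxanthin intermediate made from ketoisophorone, is taken as a purchasable chiral-pool material. Carotenoid numbering (C-3, C-5, C-6, C-8) is used in the comments for the ring ends.

## Retrosynthetic overview

1. The exocyclic Z-alkene of the ylidenebutenolide comes from E1cB loss of silanol from a vinylogous Mukaiyama aldol adduct. That aldol C–C bond joins the C15 butenolide 15 (west) to the C22 polyenynal 24 (east).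
2. 15 comes from Au-catalysed 5-endo cyclisation of α-hydroxyallene 14 (axis-to-centre transfer sets C-8), 14 from anti-SN2′ hydride opening of alkynyl epoxide 13, and 13 from Sonogashira coupling of ethynyl epoxide 9 with 3-bromobutenolide 12.
3. 9 comes from enol triflate 4 by carbonylation, Sharpless epoxidation and one-carbon homologation. 24 comes from the same triflate 4 by Sonogashira coupling with (E)-3-methylpent-2-en-4-yn-1-ol, then HWE (C4) and Wittig (C3) extension.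
4. Rings: both carbocycles are bought as actinol and the lactone as furan-2(5H)-one. Formed in the route are the epoxide (step 5) and then the dihydrofuran (step 11, which consumes the epoxide-derived oxygen); the ylidenebutenolide is completed last.

All polyene steps (13–20) are run under argon with exclusion of light.

## Route

**Step 1**
Reactants: 1 (4R,6R)-4-hydroxy-2,2,6-trimethylcyclohexan-1-one
Product: 2 (4R,6R)-4-[(tert-butyldimethylsilyl)oxy]-2,2,6-trimethylcyclohexan-1-one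
Conditions: TBSCl, imidazole, DMF, rt
Reagents that add atoms: tert-butyldimethylsilyl chloride, CC(C)(C)[Si](C)(C)Cl
Why: Standard silylation of the only hydroxyl; no stereocentre is touched.

**Step 2**
Reactants: 2 (4R,6R)-4-[(tert-butyldimethylsilyl)oxy]-2,2,6-trimethylcyclohexan-1-one
Product: 4 (4R)-4-[(tert-butyldimethylsilyl)oxy]-2,6,6-trimethylcyclohex-1-en-1-yl trifluoromethanesulfonate, via lithium enolate 3 (not isolated)
Conditions: LDA, THF, −78 °C; then PhNTf2, −78 °C → rt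
Reagents that add atoms: N-phenylbis(trifluoromethanesulfonimide), O=S(=O)(N(c1ccccc1)S(=O)(=O)C(F)(F)F)C(F)(F)F
Why: The ketone can enolise only toward C-6 (C-2 is quaternary), so a single enolate is O-triflated (enol triflate formation); the C-6 centre is erased on purpose and C-4 is untouched.

**Step 3**
Reactants: 4 (4R)-4-[(tert-butyldimethylsilyl)oxy]-2,6,6-trimethylcyclohex-1-en-1-yl trifluoromethanesulfonate
Product: 5 methyl (4R)-4-[(tert-butyldimethylsilyl)oxy]-2,6,6-trimethylcyclohex-1-ene-1-carboxylate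
Conditions: Pd(OAc)2 (5 mol %), PPh3, CO (1 atm), MeOH, Et3N, DMF, 60 °C
Reagents that add atoms: carbon monoxide, [C-]#[O+]; methanol, CO
Why: Pd-catalysed alkoxycarbonylation of the enol triflate (oxidative addition, CO insertion, methanolysis) installs C-7.

**Step 4**
Reactants: 5 methyl (4R)-4-[(tert-butyldimethylsilyl)oxy]-2,6,6-trimethylcyclohex-1-ene-1-carboxylate
Product: 6 {(4R)-4-[(tert-butyldimethylsilyl)oxy]-2,6,6-trimethylcyclohex-1-en-1-yl}methanol
Conditions: DIBAL-H, CH2Cl2, −78 → 0 °C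
Reagents that add atoms: none
Why: DIBAL-H reduces the conjugated ester 1,2 to the allylic alcohol needed for directed epoxidation.

**Step 5**
Reactants: 6 {(4R)-4-[(tert-butyldimethylsilyl)oxy]-2,6,6-trimethylcyclohex-1-en-1-yl}methanol
Product: 7 {(1R,4S,6R)-4-[(tert-butyldimethylsilyl)oxy]-2,2,6-trimethyl-7-oxabicyclo[4.1.0]heptan-1-yl}methanol
Conditions: Ti(OiPr)4, D-(−)-diethyl tartrate, t-BuOOH, 4 Å MS, CH2Cl2, −20 °C
Reagents that add atoms: tert-butyl hydroperoxide, CC(C)(C)OO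
Why: Katsuki–Sharpless asymmetric epoxidation; D-(−)-DET delivers oxygen to the face anti to the silyloxy group (matched with the substrate bias), setting both epoxide centres (5R,6R in carotenoid numbering).

**Step 6**
Reactants: 7 {(1R,4S,6R)-4-[(tert-butyldimethylsilyl)oxy]-2,2,6-trimethyl-7-oxabicyclo[4.1.0]heptan-1-yl}methanol
Product: 8 (1S,4S,6R)-4-[(tert-butyldimethylsilyl)oxy]-2,2,6-trimethyl-7-oxabicyclo[4.1.0]heptane-1-carbaldehyde
Conditions: Dess–Martin periodinane, NaHCO3, CH2Cl2, 0 °C → rt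
Reagents that add atoms: none
Why: Buffered Dess–Martin oxidation gives a non-enolisable α-epoxy aldehyde, so nothing can epimerise.

**Step 7**
Reactants: 8 (1S,4S,6R)-4-[(tert-butyldimethylsilyl)oxy]-2,2,6-trimethyl-7-oxabicyclo[4.1.0]heptane-1-carbaldehyde
Product: 9 (1R,4S,6R)-4-[(tert-butyldimethylsilyl)oxy]-1-ethynyl-2,2,6-trimethyl-7-oxabicyclo[4.1.0]heptane
Conditions: dimethyl (1-diazo-2-oxopropyl)phosphonate, K2CO3, MeOH, 0 °C → rt
Reagents that add atoms: dimethyl (1-diazo-2-oxopropyl)phosphonate, COP(=O)(OC)C(=[N+]=[N-])C(C)=O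
Why: Seyferth–Gilbert homologation with the Ohira–Bestmann reagent adds C-8 under mild base; the quaternary α-carbon cannot epimerise.

**Step 8**
Reactants: 10 furan-2(5H)-one
Product: 12 3-bromofuran-2(5H)-one, via trans-3,4-dibromolactone 11 (not isolated)
Conditions: Br2, CH2Cl2, 0 °C → rt; then Et3N, 0 °C
Reagents that add atoms: bromine, BrBr
Why: Anti bromination of the alkene followed by E1cB dehydrobromination (acidic α-H, β-bromide leaves) gives the α-bromobutenolide.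

**Step 9**
Reactants: 9 (1R,4S,6R)-4-[(tert-butyldimethylsilyl)oxy]-1-ethynyl-2,2,6-trimethyl-7-oxabicyclo[4.1.0]heptane; 12 3-bromofuran-2(5H)-one
Product: 13 3-({(1R,4S,6R)-4-[(tert-butyldimethylsilyl)oxy]-2,2,6-trimethyl-7-oxabicyclo[4.1.0]heptan-1-yl}ethynyl)furan-2(5H)-one
Conditions: PdCl2(PPh3)2 (5 mol %), CuI (10 mol %), i-Pr2NEt, THF, rt
Reagents that add atoms: none
Why: Sonogashira coupling of an electron-poor α-bromo enoate-type bromide with the terminal alkyne; the hindered amine avoids conjugate addition to the butenolide and the epoxide centres are untouched.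

**Step 10**
Reactants: 13 3-({(1R,4S,6R)-4-[(tert-butyldimethylsilyl)oxy]-2,2,6-trimethyl-7-oxabicyclo[4.1.0]heptan-1-yl}ethynyl)furan-2(5H)-one
Product: 14 3-[(aS)-2-{(2R,4S)-4-[(tert-butyldimethylsilyl)oxy]-2-hydroxy-2,6,6-trimethylcyclohexylidene}ethenyl]furan-2(5H)-one
Conditions: Pd2(dba)3·CHCl3 (2.5 mol %), n-Bu3P (5 mol %), HCO2H/Et3N (1.5 equiv each), THF, 0 °C → rt
Reagents that add atoms: none
Why: Tsuji-type Pd/formate hydrogenolysis: Pd(0) opens the propargylic epoxide anti (SN2′) to a σ-allenyl-Pd formate, and decarboxylation/reductive elimination puts H on C-8 opposite the departing oxygen, so the butenolide ends syn to the former C–O bond and the (aS) axis is set by centre-to-axis transfer.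

**Step 11**
Reactants: 14 3-[(aS)-2-{(2R,4S)-4-[(tert-butyldimethylsilyl)oxy]-2-hydroxy-2,6,6-trimethylcyclohexylidene}ethenyl]furan-2(5H)-one
Product: 15 3-{(2R,6S,7aR)-6-[(tert-butyldimethylsilyl)oxy]-4,4,7a-trimethyl-2,4,5,6,7,7a-hexahydro-1-benzofuran-2-yl}furan-2(5H)-one
Conditions: AuCl3 (5 mol %), THF, rt
Reagents that add atoms: none
Why: Au-catalysed 5-endo cycloisomerisation of an α-hydroxyallene: the tertiary OH attacks the allene terminus in the ring plane while H and the butenolide stay above and below it, so the (aS) axis is copied into the 2R centre (C-8), trans to the 7a-methyl.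

**Step 12**
Reactants: 4 (4R)-4-[(tert-butyldimethylsilyl)oxy]-2,6,6-trimethylcyclohex-1-en-1-yl trifluoromethanesulfonate; 16 (2E)-3-methylpent-2-en-4-yn-1-ol
Product: 17 (2E)-5-{(4R)-4-[(tert-butyldimethylsilyl)oxy]-2,6,6-trimethylcyclohex-1-en-1-yl}-3-methylpent-2-en-4-yn-1-ol
Conditions: Pd(PPh3)4 (5 mol %), CuI (10 mol %), i-Pr2NH, THF, rt → 40 °C
Reagents that add atoms: none
Why: Sonogashira coupling of the enol triflate with the E-enynol; the alkene geometry of 16 is carried over unchanged.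

**Step 13**
Reactants: 17 (2E)-5-{(4R)-4-[(tert-butyldimethylsilyl)oxy]-2,6,6-trimethylcyclohex-1-en-1-yl}-3-methylpent-2-en-4-yn-1-ol
Product: 18 (2E)-5-{(4R)-4-[(tert-butyldimethylsilyl)oxy]-2,6,6-trimethylcyclohex-1-en-1-yl}-3-methylpent-2-en-4-ynal
Conditions: MnO2, CH2Cl2, rt
Reagents that add atoms: none
Why: MnO2 oxidises only the allylic alcohol, under neutral conditions that do not isomerise the enyne.

**Step 14**
Reactants: 18 (2E)-5-{(4R)-4-[(tert-butyldimethylsilyl)oxy]-2,6,6-trimethylcyclohex-1-en-1-yl}-3-methylpent-2-en-4-ynal; 19 ethyl (2E)-4-(diethoxyphosphoryl)but-2-enoate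
Product: 20 ethyl (2E,4E,6E)-9-{(4R)-4-[(tert-butyldimethylsilyl)oxy]-2,6,6-trimethylcyclohex-1-en-1-yl}-7-methylnona-2,4,6-trien-8-ynoate
Conditions: LiHMDS, THF, −78 → 0 °C
Reagents that add atoms: none
Why: Vinylogous Horner–Wadsworth–Emmons olefination; the stabilised phosphonate anion gives the new disubstituted alkene E.

**Step 15**
Reactants: 20 ethyl (2E,4E,6E)-9-{(4R)-4-[(tert-butyldimethylsilyl)oxy]-2,6,6-trimethylcyclohex-1-en-1-yl}-7-methylnona-2,4,6-trien-8-ynoate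
Product: 21 (2E,4E,6E)-9-{(4R)-4-[(tert-butyldimethylsilyl)oxy]-2,6,6-trimethylcyclohex-1-en-1-yl}-7-methylnona-2,4,6-trien-8-yn-1-ol
Conditions: DIBAL-H, CH2Cl2, −78 °C
Reagents that add atoms: none
Why: 1,2-reduction of the trienoate to the allylic alcohol without touching the polyene.

**Step 16**
Reactants: 21 (2E,4E,6E)-9-{(4R)-4-[(tert-butyldimethylsilyl)oxy]-2,6,6-trimethylcyclohex-1-en-1-yl}-7-methylnona-2,4,6-trien-8-yn-1-ol
Product: 22 (2E,4E,6E)-9-{(4R)-4-[(tert-butyldimethylsilyl)oxy]-2,6,6-trimethylcyclohex-1-en-1-yl}-7-methylnona-2,4,6-trien-8-ynal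
Conditions: MnO2, CH2Cl2, rt
Reagents that add atoms: none
Why: Selective MnO2 oxidation of the polyenylic alcohol to the trienal.

**Step 17**
Reactants: 22 (2E,4E,6E)-9-{(4R)-4-[(tert-butyldimethylsilyl)oxy]-2,6,6-trimethylcyclohex-1-en-1-yl}-7-methylnona-2,4,6-trien-8-ynal; 23 2-(triphenyl-λ5-phosphanylidene)propanal
Product: 24 (2E,4E,6E,8E)-11-{(4R)-4-[(tert-butyldimethylsilyl)oxy]-2,6,6-trimethylcyclohex-1-en-1-yl}-2,9-dimethylundeca-2,4,6,8-tetraen-10-ynal
Conditions: toluene, 80 °C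
Reagents that add atoms: none
Why: Wittig reaction with a formyl-stabilised ylide gives the E trisubstituted enal; the α-methyl enal product is too unreactive to olefinate again.

**Step 18**
Reactants: 15 3-{(2R,6S,7aR)-6-[(tert-butyldimethylsilyl)oxy]-4,4,7a-trimethyl-2,4,5,6,7,7a-hexahydro-1-benzofuran-2-yl}furan-2(5H)-one; 24 (2E,4E,6E,8E)-11-{(4R)-4-[(tert-butyldimethylsilyl)oxy]-2,6,6-trimethylcyclohex-1-en-1-yl}-2,9-dimethylundeca-2,4,6,8-tetraen-10-ynal
Product: 26 5-[(2E,4E,6E,8E)-1-[(tert-butyldimethylsilyl)oxy]-11-{(4R)-4-[(tert-butyldimethylsilyl)oxy]-2,6,6-trimethylcyclohex-1-en-1-yl}-2,9-dimethylundeca-2,4,6,8-tetraen-10-yn-1-yl]-3-{(2R,6S,7aR)-6-[(tert-butyldimethylsilyl)oxy]-4,4,7a-trimethyl-2,4,5,6,7,7a-hexahydro-1-benzofuran-2-yl}furan-2(5H)-one (diastereomer mixture at the two new centres), via 2-silyloxyfuran 25 (not isolated)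
Conditions: TBSOTf, i-Pr2NEt, CH2Cl2, 0 °C (15 alone); then 24, −78 → −30 °C; Et3N-deactivated silica
Reagents that add atoms: tert-butyldimethylsilyl trifluoromethanesulfonate, CC(C)(C)[Si](C)(C)OS(=O)(=O)C(F)(F)F
Why: Vinylogous Mukaiyama aldol: the silyloxyfuran formed in situ attacks the silyl-activated enal 1,2 through its free C-5 (C-3 is blocked), and the two new centres need no control because both are erased in step 19; low temperature and excess amine protect the allylic C-8–O bond.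

**Step 19**
Reactants: 26 (the silylated aldol adduct above)
Product: 27 (5Z)-5-[(2E,4E,6E,8E)-11-{(4R)-4-[(tert-butyldimethylsilyl)oxy]-2,6,6-trimethylcyclohex-1-en-1-yl}-2,9-dimethylundeca-2,4,6,8-tetraen-10-yn-1-ylidene]-3-{(2R,6S,7aR)-6-[(tert-butyldimethylsilyl)oxy]-4,4,7a-trimethyl-2,4,5,6,7,7a-hexahydro-1-benzofuran-2-yl}furan-2(5H)-one
Conditions: DBU, CH2Cl2, 0 °C → rt
Reagents that add atoms: none
Why: E1cB elimination: DBU removes the acidic γ-H (2-oxidofuran) and silanolate leaves, so all diastereomers converge on the thermodynamically favoured Z-γ-alkylidenebutenolide; a minor E isomer is removed by chromatography.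

**Step 20**
Reactants: 27 (the bis-silyl ether above)
Product: 28 (5Z)-5-[(2E,4E,6E,8E)-11-{(4R)-4-hydroxy-2,6,6-trimethylcyclohex-1-en-1-yl}-2,9-dimethylundeca-2,4,6,8-tetraen-10-yn-1-ylidene]-3-[(2R,6S,7aR)-6-hydroxy-4,4,7a-trimethyl-2,4,5,6,7,7a-hexahydro-1-benzofuran-2-yl]furan-2(5H)-one
Conditions: HF·pyridine, excess pyridine, THF, 0 °C → rt
Reagents that add atoms: none
Why: Pyridine-buffered fluoride desilylation removes both secondary TBS ethers without opening the lactone (no strong base) or ionising the C-8–O bond (no strong acid).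

## Compound list

1 | (4R,6R)-4-hydroxy-2,2,6-trimethylcyclohexan-1-one (actinol) | O=C1C(C)(C)C[C@H](O)C[C@H]1C | starting material
2 | (4R,6R)-4-[(tert-butyldimethylsilyl)oxy]-2,2,6-trimethylcyclohexan-1-one | O=C1C(C)(C)C[C@H](O[Si](C)(C)C(C)(C)C)C[C@H]1C | intermediate
3 | lithium (4R)-4-[(tert-butyldimethylsilyl)oxy]-2,6,6-trimethylcyclohex-1-en-1-olate | [Li+].[O-]C1=C(C)C[C@@H](O[Si](C)(C)C(C)(C)C)CC1(C)C | intermediate (not isolated)
4 | (4R)-4-[(tert-butyldimethylsilyl)oxy]-2,6,6-trimethylcyclohex-1-en-1-yl trifluoromethanesulfonate | CC1=C(OS(=O)(=O)C(F)(F)F)C(C)(C)C[C@H](O[Si](C)(C)C(C)(C)C)C1 | intermediate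
5 | methyl (4R)-4-[(tert-butyldimethylsilyl)oxy]-2,6,6-trimethylcyclohex-1-ene-1-carboxylate | COC(=O)C1=C(C)C[C@@H](O[Si](C)(C)C(C)(C)C)CC1(C)C | intermediate
6 | {(4R)-4-[(tert-butyldimethylsilyl)oxy]-2,6,6-trimethylcyclohex-1-en-1-yl}methanol | OCC1=C(C)C[C@@H](O[Si](C)(C)C(C)(C)C)CC1(C)C | intermediate
7 | {(1R,4S,6R)-4-[(tert-butyldimethylsilyl)oxy]-2,2,6-trimethyl-7-oxabicyclo[4.1.0]heptan-1-yl}methanol | OC[C@@]12O[C@]1(C)C[C@@H](O[Si](C)(C)C(C)(C)C)CC2(C)C | intermediate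
8 | (1S,4S,6R)-4-[(tert-butyldimethylsilyl)oxy]-2,2,6-trimethyl-7-oxabicyclo[4.1.0]heptane-1-carbaldehyde | O=C[C@@]12O[C@]1(C)C[C@@H](O[Si](C)(C)C(C)(C)C)CC2(C)C | intermediate
9 | (1R,4S,6R)-4-[(tert-butyldimethylsilyl)oxy]-1-ethynyl-2,2,6-trimethyl-7-oxabicyclo[4.1.0]heptane | C#C[C@@]12O[C@]1(C)C[C@@H](O[Si](C)(C)C(C)(C)C)CC2(C)C | intermediate
10 | furan-2(5H)-one | O=C1OCC=C1 | starting material
11 | trans-3,4-dibromodihydrofuran-2(3H)-one (racemic, one enantiomer drawn) | O=C1OC[C@H](Br)[C@H]1Br | intermediate (not isolated)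
12 | 3-bromofuran-2(5H)-one | O=C1OCC=C1Br | intermediate
13 | 3-({(1R,4S,6R)-4-[(tert-butyldimethylsilyl)oxy]-2,2,6-trimethyl-7-oxabicyclo[4.1.0]heptan-1-yl}ethynyl)furan-2(5H)-one | O=C1OCC=C1C#C[C@@]23O[C@]2(C)C[C@@H](O[Si](C)(C)C(C)(C)C)CC3(C)C | intermediate
14 | 3-[(aS)-2-{(2R,4S)-4-[(tert-butyldimethylsilyl)oxy]-2-hydroxy-2,6,6-trimethylcyclohexylidene}ethenyl]furan-2(5H)-one | O=C1OCC=C1C([H])=[C@]=C2C(C)(C)C[C@H](O[Si](C)(C)C(C)(C)C)C[C@@]2(C)O | intermediate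
15 | 3-{(2R,6S,7aR)-6-[(tert-butyldimethylsilyl)oxy]-4,4,7a-trimethyl-2,4,5,6,7,7a-hexahydro-1-benzofuran-2-yl}furan-2(5H)-one | O=C1OCC=C1[C@H]2C=C3C(C)(C)C[C@H](O[Si](C)(C)C(C)(C)C)C[C@@]3(C)O2 | intermediate
16 | (2E)-3-methylpent-2-en-4-yn-1-ol | C#C/C(C)=C/CO | starting material
17 | (2E)-5-{(4R)-4-[(tert-butyldimethylsilyl)oxy]-2,6,6-trimethylcyclohex-1-en-1-yl}-3-methylpent-2-en-4-yn-1-ol | CC1=C(C#C/C(C)=C/CO)C(C)(C)C[C@H](O[Si](C)(C)C(C)(C)C)C1 | intermediate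
18 | (2E)-5-{(4R)-4-[(tert-butyldimethylsilyl)oxy]-2,6,6-trimethylcyclohex-1-en-1-yl}-3-methylpent-2-en-4-ynal | CC1=C(C#C/C(C)=C/C=O)C(C)(C)C[C@H](O[Si](C)(C)C(C)(C)C)C1 | intermediate
19 | ethyl (2E)-4-(diethoxyphosphoryl)but-2-enoate | CCOC(=O)/C=C/CP(=O)(OCC)OCC | starting material
20 | ethyl (2E,4E,6E)-9-{(4R)-4-[(tert-butyldimethylsilyl)oxy]-2,6,6-trimethylcyclohex-1-en-1-yl}-7-methylnona-2,4,6-trien-8-ynoate | CC1=C(C#C/C(C)=C/C=C/C=C/C(=O)OCC)C(C)(C)C[C@H](O[Si](C)(C)C(C)(C)C)C1 | intermediate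
21 | (2E,4E,6E)-9-{(4R)-4-[(tert-butyldimethylsilyl)oxy]-2,6,6-trimethylcyclohex-1-en-1-yl}-7-methylnona-2,4,6-trien-8-yn-1-ol | CC1=C(C#C/C(C)=C/C=C/C=C/CO)C(C)(C)C[C@H](O[Si](C)(C)C(C)(C)C)C1 | intermediate
22 | (2E,4E,6E)-9-{(4R)-4-[(tert-butyldimethylsilyl)oxy]-2,6,6-trimethylcyclohex-1-en-1-yl}-7-methylnona-2,4,6-trien-8-ynal | CC1=C(C#C/C(C)=C/C=C/C=C/C=O)C(C)(C)C[C@H](O[Si](C)(C)C(C)(C)C)C1 | intermediate
23 | 2-(triphenyl-λ5-phosphanylidene)propanal | CC(C=O)=P(c1ccccc1)(c1ccccc1)c1ccccc1 | starting material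
24 | (2E,4E,6E,8E)-11-{(4R)-4-[(tert-butyldimethylsilyl)oxy]-2,6,6-trimethylcyclohex-1-en-1-yl}-2,9-dimethylundeca-2,4,6,8-tetraen-10-ynal | CC1=C(C#C/C(C)=C/C=C/C=C/C=C(C)/C=O)C(C)(C)C[C@H](O[Si](C)(C)C(C)(C)C)C1 | intermediate
25 | 2-[(tert-butyldimethylsilyl)oxy]-3-{(2R,6S,7aR)-6-[(tert-butyldimethylsilyl)oxy]-4,4,7a-trimethyl-2,4,5,6,7,7a-hexahydro-1-benzofuran-2-yl}furan | CC(C)(C)[Si](C)(C)Oc1occc1[C@H]2C=C3C(C)(C)C[C@H](O[Si](C)(C)C(C)(C)C)C[C@@]3(C)O2 | intermediate (not isolated)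
26 | 5-[(2E,4E,6E,8E)-1-[(tert-butyldimethylsilyl)oxy]-11-{(4R)-4-[(tert-butyldimethylsilyl)oxy]-2,6,6-trimethylcyclohex-1-en-1-yl}-2,9-dimethylundeca-2,4,6,8-tetraen-10-yn-1-yl]-3-{(2R,6S,7aR)-6-[(tert-butyldimethylsilyl)oxy]-4,4,7a-trimethyl-2,4,5,6,7,7a-hexahydro-1-benzofuran-2-yl}furan-2(5H)-one (mixture at lactone C-5 and the carbinol carbon) | CC1=C(C#C/C(C)=C/C=C/C=C/C=C(C)/C(O[Si](C)(C)C(C)(C)C)C2OC(=O)C([C@H]3C=C4C(C)(C)C[C@H](O[Si](C)(C)C(C)(C)C)C[C@@]4(C)O3)=C2)C(C)(C)C[C@H](O[Si](C)(C)C(C)(C)C)C1 | intermediate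
27 | (5Z)-5-[(2E,4E,6E,8E)-11-{(4R)-4-[(tert-butyldimethylsilyl)oxy]-2,6,6-trimethylcyclohex-1-en-1-yl}-2,9-dimethylundeca-2,4,6,8-tetraen-10-yn-1-ylidene]-3-{(2R,6S,7aR)-6-[(tert-butyldimethylsilyl)oxy]-4,4,7a-trimethyl-2,4,5,6,7,7a-hexahydro-1-benzofuran-2-yl}furan-2(5H)-one | CC1=C(C#C/C(C)=C/C=C/C=C/C=C(C)/C=C2/C=C([C@H]3C=C4C(C)(C)C[C@H](O[Si](C)(C)C(C)(C)C)C[C@@]4(C)O3)C(=O)O2)C(C)(C)C[C@H](O[Si](C)(C)C(C)(C)C)C1 | intermediate
28 | (5Z)-5-[(2E,4E,6E,8E)-11-{(4R)-4-hydroxy-2,6,6-trimethylcyclohex-1-en-1-yl}-2,9-dimethylundeca-2,4,6,8-tetraen-10-yn-1-ylidene]-3-[(2R,6S,7aR)-6-hydroxy-4,4,7a-trimethyl-2,4,5,6,7,7a-hexahydro-1-benzofuran-2-yl]furan-2(5H)-one | CC1=C(C#C/C(C)=C/C=C/C=C/C=C(C)/C=C2/C=C([C@H]3C=C4C(C)(C)C[C@H](O)C[C@@]4(C)O3)C(=O)O2)C(C)(C)C[C@H](O)C1 | target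

## Step count and risks

Total step count: 20. Longest linear sequence: 13 steps (1–7, 9–11, 18–20, from actinol 1).

**Step 10 (anti-SN2′ hydrogenolysis).** The allenyl-palladium intermediate may equilibrate and erode the anti selectivity, or palladium hydride may attack the unsaturated lactone. The fallback drops the allene and uses the classical epoxide-to-furanoid rearrangement. It sets out from alkyne 9: Pd-catalysed hydrostannylation (Bu3SnH, PdCl2(PPh3)2, THF, 0 °C) gives tributyl{(E)-2-[(1S,4S,6R)-4-(tert-butyldimethylsilyloxy)-2,2,6-trimethyl-7-oxabicyclo[4.1.0]heptan-1-yl]ethenyl}stannane F1. Stille coupling of this with 12 (Pd2(dba)3, AsPh3, NMP, rt) gives the epoxyvinyl butenolide 3-{(E)-2-[(1S,4S,6R)-4-(tert-butyldimethylsilyloxy)-2,2,6-trimethyl-7-oxabicyclo[4.1.0]heptan-1-yl]ethenyl}furan-2(5H)-one F2. Catalytic camphorsulfonic acid in CH2Cl2 at 0 °C opens the epoxide to a pentadienyl cation that the C-5 oxygen recaptures at C-8, giving 15 and its C-2 epimer, the (2S,6S,7aR) butenolide F3. The two are separated by chromatography and the wrong epimer is re-equilibrated with the same acid. This fallback is not stereoselective at C-8 (roughly 1:1), and it comes back to the route at 15.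

**Step 11 (gold cyclisation).** The electron-poor vinylallene may react slowly or follow other gold-mediated pathways. The fallback replaces metal catalysis by halocyclisation and reduction. It sets out from 14: N-iodosuccinimide in CH2Cl2 at 0 °C gives, by the same in-plane 5-endo attack of the hydroxyl, the vinyl iodide 3-{(2S,6S,7aR)-6-(tert-butyldimethylsilyloxy)-3-iodo-4,4,7a-trimethyl-2,4,5,6,7,7a-hexahydro-1-benzofuran-2-yl}furan-2(5H)-one F4 (same spatial arrangement at C-2; the descriptor changes only because of iodine). Pd-catalysed formate reduction (Pd(OAc)2, PPh3, HCO2H, Et3N, DMF, 40 °C) removes the iodine, and the route is rejoined at 15.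

**Step 18 (vinylogous aldol with the full polyenal).** The long polyenal and its polyenylic silyl ether may not survive silyl triflate, or addition may be sluggish. The fallback keeps the aldol for a small robust aldehyde and unites the halves by Stille coupling instead. It sets out from 15 and 18 and comes back at 27. Zirconium-catalysed carboalumination of propargyl alcohol followed by iodine gives (2E)-3-iodo-2-methylprop-2-en-1-ol F5, and MnO2 gives (2E)-3-iodo-2-methylprop-2-enal F6. Under the conditions of steps 18 and 19, 15 and this aldehyde give first the silylated aldol 5-[(2E)-1-(tert-butyldimethylsilyloxy)-3-iodo-2-methylprop-2-en-1-yl]-3-(hexahydrobenzofuranyl)furan-2(5H)-one F7 and then the iodo-diene (5Z)-5-[(2E)-3-iodo-2-methylprop-2-en-1-ylidene]-3-(hexahydrobenzofuranyl)furan-2(5H)-one F8. Separately, enynal 18 is extended with the known diethyl [(2E)-3-(tributylstannyl)prop-2-en-1-yl]phosphonate (LiHMDS, THF/DMPU, −78 °C) to tributyl{(1E,3E,5E)-8-[(4R)-4-(tert-butyldimethylsilyloxy)-2,6,6-trimethylcyclohex-1-en-1-yl]-6-methylocta-1,3,5-trien-7-yn-1-yl}stannane F9. Stille coupling of the iodo-diene with this stannane (Pd2(dba)3, AsPh3, NMP, rt, dark) gives 27.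

## Further compounds

F1 | step 10 | tributyl{(E)-2-[(1S,4S,6R)-4-(tert-butyldimethylsilyloxy)-2,2,6-trimethyl-7-oxabicyclo[4.1.0]heptan-1-yl]ethenyl}stannane | CCCC[Sn](CCCC)(CCCC)/C=C/[C@@]12O[C@]1(C)C[C@@H](O[Si](C)(C)C(C)(C)C)CC2(C)C
F2 | step 10 | 3-{(E)-2-[(1S,4S,6R)-4-(tert-butyldimethylsilyloxy)-2,2,6-trimethyl-7-oxabicyclo[4.1.0]heptan-1-yl]ethenyl}furan-2(5H)-one | O=C1OCC=C1/C=C/[C@@]23O[C@]2(C)C[C@@H](O[Si](C)(C)C(C)(C)C)CC3(C)C
F3 | step 10 | 3-{(2S,6S,7aR)-6-(tert-butyldimethylsilyloxy)-4,4,7a-trimethyl-2,4,5,6,7,7a-hexahydro-1-benzofuran-2-yl}furan-2(5H)-one (C-2 epimer of 15) | O=C1OCC=C1[C@@H]2C=C3C(C)(C)C[C@H](O[Si](C)(C)C(C)(C)C)C[C@@]3(C)O2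
F4 | step 11 | 3-{(2S,6S,7aR)-6-(tert-butyldimethylsilyloxy)-3-iodo-4,4,7a-trimethyl-2,4,5,6,7,7a-hexahydro-1-benzofuran-2-yl}furan-2(5H)-one | O=C1OCC=C1[C@H]2C(I)=C3C(C)(C)C[C@H](O[Si](C)(C)C(C)(C)C)C[C@@]3(C)O2
F5 | step 18 | (2E)-3-iodo-2-methylprop-2-en-1-ol | I/C=C(C)/CO
F6 | step 18 | (2E)-3-iodo-2-methylprop-2-enal | I/C=C(C)/C=O
F7 | step 18 | 5-[(2E)-1-(tert-butyldimethylsilyloxy)-3-iodo-2-methylprop-2-en-1-yl]-3-{(2R,6S,7aR)-6-(tert-butyldimethylsilyloxy)-4,4,7a-trimethyl-2,4,5,6,7,7a-hexahydro-1-benzofuran-2-yl}furan-2(5H)-one (diastereomer mixture) | I/C=C(C)/C(O[Si](C)(C)C(C)(C)C)C1OC(=O)C([C@H]2C=C3C(C)(C)C[C@H](O[Si](C)(C)C(C)(C)C)C[C@@]3(C)O2)=C1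
F8 | step 18 | (5Z)-5-[(2E)-3-iodo-2-methylprop-2-en-1-ylidene]-3-{(2R,6S,7aR)-6-(tert-butyldimethylsilyloxy)-4,4,7a-trimethyl-2,4,5,6,7,7a-hexahydro-1-benzofuran-2-yl}furan-2(5H)-one | I/C=C(C)/C=C1/C=C([C@H]2C=C3C(C)(C)C[C@H](O[Si](C)(C)C(C)(C)C)C[C@@]3(C)O2)C(=O)O1
F9 | step 18 | tributyl{(1E,3E,5E)-8-[(4R)-4-(tert-butyldimethylsilyloxy)-2,6,6-trimethylcyclohex-1-en-1-yl]-6-methylocta-1,3,5-trien-7-yn-1-yl}stannane | CC1=C(C#C/C(C)=C/C=C/C=C/[Sn](CCCC)(CCCC)CCCC)C(C)(C)C[C@H](O[Si](C)(C)C(C)(C)C)C1
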